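Add up, at each reading of the north flask, what the solid substrate has lost and what target has gained.

- north: solid substrate 0.087 M; the very flask that is asked about, followed so far
- flask: solid substrate 0.087 M; time 3.0 h

north run (percent of the solid substrate charged)

| time / min | target / % | solid substrate / % |
|---|---|---|
| 8.00 | 0 | 96.4 |
| 15.0 | 2.0 | 95.4 |
| 25.0 | 1.8 | 93.7 |
| 50.0 | 10.2 | 83.0 |
| 90.0 | 18.9 | 75.3 |

(readings scatter by 1 percentage point)

- solid substrate is a solid; its amount is given per volume of the solution
- at the start none of the solid substrate is in solution

1. amount of target in percent of the solid substrate charged, at 20 min, 50 min, 2.0 h and 3.0 h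

I turned the question round and asked what would have to be true for target not to rise in a straight line. As the zero of my scale I took the case where each further percent lost by the solid substrate reaches target. The share of the charge that is neither solid substrate nor target then stays flat, a steady state. The rise of target would bend if that share grew, or if the solid substrate slowed its pace. From 25.0 min to 90.0 min it read 4.50%, 6.80% and 5.80%, with a mean of 5.70%. I called this mean the gap G. Its rise of 1.3 percentage points was smaller than the scatter of one gap, 1.4 points, so I held G flat and, as my own assumption, kept the solid's average pace up to 90.0 min:

target(t) = solid substrate lost by t − G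

target(2.0 h) = 32.9% − 5.70% = 27.2%

target(3.0 h) = 49.4% − 5.70% = 43.7%

The forecast gave 2.5%, 9.5%, 25% and 37%, lower at 3.0 h than my line; it drew its own line through the readings and added that “Shrinking surface area or product effects may slow it slightly”.

The flask gave 2.58%, 9.40%, 24.1% and 35.2%.

    starting material → target (k = 0.0620 min⁻¹)
    solid substrate ⇌ starting material, rate k2*(cs2 - [starting material]) while solid is left; crystals form when [starting material] > cs2 (solubility = 40.0 mM, k = 0.00720 min⁻¹)
    target ⇌ isomer of the product (K = 0.710, k = 0.00750 min⁻¹)

In this flask the solid substrate kept going into solution, 53.9% of the charge net by 3.0 h, while starting material stood at 4.77% after 1.50 h and 4.78% after 3.00 h and turned into target. Target meanwhile passed into isomer of the product, which reached 4.30% after 1.50 h and 13.9% after 3.00 h, and G stood at 18.7% at the end, above my 5.70%. My line stood 8.5 points above target at 3.0 h, and at twice the time, in the late run, it stood at 93.1%, higher than the 63.4% of target found.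

The readings were generated by integration on assumed constants, and the scatter is random.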